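## Retrosynthetic overview

1. The C2–O aryl ether is cut first: hydroquinone 25 (ring B, brought in intact) displaces the sulfonyl group of 2-methanesulfonylchromone 24. The last forward step frees the 5-OH by chelation-controlled cleavage of the peri ethyl ether.
2. Ring C is cut at O1–C2 and C2–C3: carbon disulfide supplies C2 to the o-hydroxyacetophenone 19, whose acetyl group (C4, C3) is placed on C4a of phenol 14 by directed ortho metalation.
3. Ring A is made first, by Danheiser benzannulation of 3-ethoxycyclobutenone 4 with the prenylated methoxyalkyne 9 (bonds C8a–C8, C7–C6, C8a–C4a). The strategy rests on the ring A pattern: the C8 prenyl group lies between the oxygen on C8a and the methoxy group on C7, and C5 carries a third, differently substituted oxygen.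
4. Compound 4 comes from ethoxyacetylene and ketene, and 9 from chloroacetaldehyde dimethyl acetal and prenyl bromide. Ring order: A, then C.

Key step: step 3

Remark on the chemistry: the target is achiral, so no stereocontrol is needed; intermediates 11, 17 and 23 are racemic and transient. Hydroquinone is used unprotected and in excess.

## Route

Step 1
Reactants: 1 ethoxyacetylene; 2 acetyl chloride
Product: 4 3-ethoxycyclobut-2-en-1-one, via ketene 3 (not isolated)
Conditions: Et3N, Et2O, 0 °C → rt, slow addition of 2 to excess 1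
Reagents that add atoms: none
Why: Triethylamine dehydrochlorinates acetyl chloride to ketene, which is trapped by the electron-rich ynol ether in a thermal [2+2] cycloaddition; the CH terminus of 1 bonds to the ketene carbonyl carbon, so the ethoxy group ends on C3 of the cyclobutenone.

Step 2
Reactants: 5 chloroacetaldehyde dimethyl acetal; 6 prenyl bromide
Product: 9 1-methoxy-5-methylhex-4-en-1-yne, via 2-chlorovinyl methyl ether 7 (not isolated), via lithium methoxyacetylide 8 (not isolated)
Conditions: LiNEt2 (3.1 equiv, from n-BuLi and Et2NH), THF, 0 °C; then 6, DMPU, −78 °C → rt; H2O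
Reagents that add atoms: none
Why: The lithium amide effects two successive eliminations (methanol, then hydrogen chloride) and deprotonates the methoxyacetylene so formed; the acetylide is then alkylated by SN2 at the primary allylic carbon of 6 in the dipolar cosolvent.

Step 3
Reactants: 4 3-ethoxycyclobut-2-en-1-one; 9 1-methoxy-5-methylhex-4-en-1-yne
Product: 14 5-ethoxy-3-methoxy-2-(3-methylbut-2-en-1-yl)phenol, via vinylketene 10 (not isolated), via 4-vinylcyclobutenone 11 (not isolated), via dienylketene 12 (not isolated), via cyclohexadienone 13 (not isolated)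
Conditions: 4 (1.0 equiv), 9 (1.3 equiv), PhMe, 80 °C then 110 °C, sealed tube
Reagents that add atoms: none
Why: Heating opens 4 by a four-electron electrocyclic reaction to vinylketene 10, and the prenyl-bearing alkyne carbon of 9 attacks its ketene carbon (future C8a) in a [2+2] cycloaddition that forms C8a–C8 and C7–C6 and gives 11. A second four-electron ring opening gives dienylketene 12, which closes ring A by a thermally allowed disrotatory six-electron electrocyclization (C8a–C4a) to dienone 13, and this tautomerizes to phenol 14. The closest known reaction type is the Danheiser benzannulation of cyclobutenones with alkoxyalkynes, which delivers 2-alkyl-3-alkoxyphenols. No stereocenter is formed. The selectivity needed is the orientation of the [2+2] step; the oxygen lone pair of the ynol ether makes the carbon-substituted terminus the nucleophile, which puts the prenyl group between the OH and OMe groups. Because the alkyne is a methyl ether, the retro-ene loss of an alkene that limits ethyl ynol ethers on heating is not available, and the donor-stabilized cyclobutenone 4 is expected to be the slow partner, hence the staged heating.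

Step 4
Reactants: 14 5-ethoxy-3-methoxy-2-(3-methylbut-2-en-1-yl)phenol
Product: 15 5-ethoxy-1-methoxy-3-(methoxymethoxy)-2-(3-methylbut-2-en-1-yl)benzene
Conditions: MOMCl, iPr2NEt, CH2Cl2, 0 °C → rt
Reagents that add atoms: chloromethyl methyl ether, COCCl
Why: O-Alkylation of the phenol (Williamson type) masks the acidic OH and installs the strongest ortho-directing group on the ring for the next step.

Step 5
Reactants: 15 5-ethoxy-1-methoxy-3-(methoxymethoxy)-2-(3-methylbut-2-en-1-yl)benzene
Product: 18 1-[6-ethoxy-4-methoxy-2-(methoxymethoxy)-3-(3-methylbut-2-en-1-yl)phenyl]ethan-1-one, via aryllithium 16 (not isolated), via lithium hemiaminal 17 (not isolated)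
Conditions: n-BuLi, TMEDA, THF, −20 → 0 °C; then MeC(O)N(OMe)Me, −78 → 0 °C; H2O
Reagents that add atoms: N-methoxy-N-methylacetamide, CON(C)C(C)=O
Why: Directed ortho metalation: the chelating methoxymethoxy group and the ethoxy group together direct n-BuLi to the ring CH between them (future C4a), the methoxy group being buttressed by the prenyl group, and the aryllithium adds once to the Weinreb amide because the chelated adduct 17 collapses to the ketone only on work-up.

Step 6
Reactants: 18 1-[6-ethoxy-4-methoxy-2-(methoxymethoxy)-3-(3-methylbut-2-en-1-yl)phenyl]ethan-1-one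
Product: 19 1-[6-ethoxy-2-hydroxy-4-methoxy-3-(3-methylbut-2-en-1-yl)phenyl]ethan-1-one
Conditions: aq. HCl (3 M), MeOH, rt
Reagents that add atoms: none
Why: Acid-catalysed acetal methanolysis removes the methoxymethyl group, helped by the hydrogen bond of the freed phenol to the ortho ketone; dilute acid at room temperature should spare the trisubstituted alkene.

Step 7
Reactants: 19 1-[6-ethoxy-2-hydroxy-4-methoxy-3-(3-methylbut-2-en-1-yl)phenyl]ethan-1-one
Product: 21 5-ethoxy-4-hydroxy-7-methoxy-8-(3-methylbut-2-en-1-yl)-2H-chromene-2-thione, via β-keto dithioate 20 (not isolated)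
Conditions: CS2, KOtBu (3.5 equiv), THF, 0 °C → rt; then 1 M HCl, 0 °C
Reagents that add atoms: carbon disulfide, S=C=S
Why: The potassium enolate of the methyl ketone adds to carbon disulfide (Claisen-type condensation), and the dithioate cyclizes through the ortho phenol oxygen with loss of hydrogen sulfide, closing ring C at O1–C2.

Step 8
Reactants: 21 5-ethoxy-4-hydroxy-7-methoxy-8-(3-methylbut-2-en-1-yl)-2H-chromene-2-thione
Product: 22 5-ethoxy-7-methoxy-8-(3-methylbut-2-en-1-yl)-2-(methylsulfanyl)-4H-chromen-4-one
Conditions: MeI, K2CO3, acetone, rt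
Reagents that add atoms: iodomethane, CI
Why: SN2 methylation occurs on the soft sulfur of the ambident thione anion, which fixes the chromone tautomer.

Step 9
Reactants: 22 5-ethoxy-7-methoxy-8-(3-methylbut-2-en-1-yl)-2-(methylsulfanyl)-4H-chromen-4-one
Product: 24 5-ethoxy-2-(methanesulfonyl)-7-methoxy-8-(3-methylbut-2-en-1-yl)-4H-chromen-4-one, via sulfoxide 23 (not isolated)
Conditions: (NH4)6Mo7O24·4H2O (cat.), 30% aq. H2O2, EtOH, 0 °C → rt
Reagents that add atoms: hydrogen peroxide, OO
Why: Molybdate-catalysed oxidation with hydrogen peroxide takes sulfides through the sulfoxide to the sulfone without epoxidizing trisubstituted alkenes, as in the routine preparation of heteroaryl sulfones for Julia–Kocienski olefination, so the prenyl double bond should survive.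

Step 10
Reactants: 24 5-ethoxy-2-(methanesulfonyl)-7-methoxy-8-(3-methylbut-2-en-1-yl)-4H-chromen-4-one; 25 hydroquinone
Product: 26 5-ethoxy-2-(4-hydroxyphenoxy)-7-methoxy-8-(3-methylbut-2-en-1-yl)-4H-chromen-4-one
Conditions: 25 (5 equiv), K2CO3, DMF, 0 °C → rt, argon, slow addition of 24
Reagents that add atoms: none
Why: Addition–elimination at C2 (vinylogous nucleophilic acyl substitution): the phenoxide adds to the sulfonyl-activated enone carbon and methanesulfinate leaves, while the excess of hydroquinone holds the reaction at monoarylation.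

Step 11
Reactants: 26 5-ethoxy-2-(4-hydroxyphenoxy)-7-methoxy-8-(3-methylbut-2-en-1-yl)-4H-chromen-4-one
Product: 27 7-O-methylepimedonin G, 5-hydroxy-2-(4-hydroxyphenoxy)-7-methoxy-8-(3-methylbut-2-en-1-yl)-4H-chromen-4-one
Conditions: MgI2 (anhydrous, 4 equiv), THF–PhMe, 80 °C; then aq. NH4Cl
Reagents that add atoms: none
Why: Chelation-controlled ether cleavage: magnesium binds the C4 carbonyl oxygen and the peri 5-oxygen and iodide removes the ethyl group by SN2; the unchelated 7-methoxy group is not activated, and the prenyl group, which has no free ortho hydroxyl, is not exposed to protic acid.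

## Compound list

1 | ethoxyacetylene (ethoxyethyne) | CCOC#C | starting material
2 | acetyl chloride | CC(=O)Cl | starting material
3 | ketene (ethenone) | C=C=O | intermediate (not isolated)
4 | 3-ethoxycyclobut-2-en-1-one | CCOC1=CC(=O)C1 | intermediate
5 | chloroacetaldehyde dimethyl acetal (2-chloro-1,1-dimethoxyethane) | COC(CCl)OC | starting material
6 | prenyl bromide (1-bromo-3-methylbut-2-ene) | CC(C)=CCBr | starting material
7 | 2-chlorovinyl methyl ether (1-chloro-2-methoxyethene, E/Z mixture) | COC=CCl | intermediate (not isolated)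
8 | lithium methoxyacetylide | [Li]C#COC | intermediate (not isolated)
9 | 1-methoxy-5-methylhex-4-en-1-yne | COC#CCC=C(C)C | intermediate
10 | 3-ethoxybuta-1,3-dien-1-one (vinylketene) | C=C(OCC)C=C=O | intermediate (not isolated)
11 | 4-(1-ethoxyethenyl)-3-methoxy-2-(3-methylbut-2-en-1-yl)cyclobut-2-en-1-one (racemic) | C=C(OCC)C1C(=O)C(CC=C(C)C)=C1OC | intermediate (not isolated)
12 | (3E)-5-ethoxy-3-methoxy-2-(3-methylbut-2-en-1-yl)hexa-1,3,5-trien-1-one (dienylketene) | O=C=C(CC=C(C)C)/C(OC)=C\C(OCC)=C | intermediate (not isolated)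
13 | 5-ethoxy-3-methoxy-2-(3-methylbut-2-en-1-yl)cyclohexa-2,4-dien-1-one | O=C1CC(OCC)=CC(OC)=C1CC=C(C)C | intermediate (not isolated)
14 | 5-ethoxy-3-methoxy-2-(3-methylbut-2-en-1-yl)phenol | CCOc1cc(O)c(CC=C(C)C)c(OC)c1 | intermediate
15 | 5-ethoxy-1-methoxy-3-(methoxymethoxy)-2-(3-methylbut-2-en-1-yl)benzene | CCOc1cc(OCOC)c(CC=C(C)C)c(OC)c1 | intermediate
16 | [2-ethoxy-4-methoxy-6-(methoxymethoxy)-5-(3-methylbut-2-en-1-yl)phenyl]lithium | CCOc1c([Li])c(OCOC)c(CC=C(C)C)c(OC)c1 | intermediate (not isolated)
17 | lithium 1-[6-ethoxy-4-methoxy-2-(methoxymethoxy)-3-(3-methylbut-2-en-1-yl)phenyl]-1-[methoxy(methyl)amino]ethan-1-olate (racemic) | CCOc1c(C(C)(O[Li])N(C)OC)c(OCOC)c(CC=C(C)C)c(OC)c1 | intermediate (not isolated)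
18 | 1-[6-ethoxy-4-methoxy-2-(methoxymethoxy)-3-(3-methylbut-2-en-1-yl)phenyl]ethan-1-one | CCOc1c(C(C)=O)c(OCOC)c(CC=C(C)C)c(OC)c1 | intermediate
19 | 1-[6-ethoxy-2-hydroxy-4-methoxy-3-(3-methylbut-2-en-1-yl)phenyl]ethan-1-one | CCOc1cc(OC)c(CC=C(C)C)c(O)c1C(C)=O | intermediate
20 | 3-[6-ethoxy-2-hydroxy-4-methoxy-3-(3-methylbut-2-en-1-yl)phenyl]-3-oxopropanedithioic acid (present as its potassium salt) | CCOc1cc(OC)c(CC=C(C)C)c(O)c1C(=O)CC(=S)S | intermediate (not isolated)
21 | 5-ethoxy-4-hydroxy-7-methoxy-8-(3-methylbut-2-en-1-yl)-2H-chromene-2-thione | CCOc1cc(OC)c(CC=C(C)C)c2oc(=S)cc(O)c12 | intermediate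
22 | 5-ethoxy-7-methoxy-8-(3-methylbut-2-en-1-yl)-2-(methylsulfanyl)-4H-chromen-4-one | CCOc1cc(OC)c(CC=C(C)C)c2oc(SC)cc(=O)c12 | intermediate
23 | 5-ethoxy-2-(methanesulfinyl)-7-methoxy-8-(3-methylbut-2-en-1-yl)-4H-chromen-4-one (racemic at sulfur) | CCOc1cc(OC)c(CC=C(C)C)c2oc(S(C)=O)cc(=O)c12 | intermediate (not isolated)
24 | 5-ethoxy-2-(methanesulfonyl)-7-methoxy-8-(3-methylbut-2-en-1-yl)-4H-chromen-4-one | CCOc1cc(OC)c(CC=C(C)C)c2oc(S(C)(=O)=O)cc(=O)c12 | intermediate
25 | hydroquinone (benzene-1,4-diol) | Oc1ccc(O)cc1 | starting material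
26 | 5-ethoxy-2-(4-hydroxyphenoxy)-7-methoxy-8-(3-methylbut-2-en-1-yl)-4H-chromen-4-one | CCOc1cc(OC)c(CC=C(C)C)c2oc(Oc3ccc(O)cc3)cc(=O)c12 | intermediate
27 | 7-O-methylepimedonin G, 5-hydroxy-2-(4-hydroxyphenoxy)-7-methoxy-8-(3-methylbut-2-en-1-yl)-4H-chromen-4-one | COc1cc(O)c2c(=O)cc(Oc3ccc(O)cc3)oc2c1CC=C(C)C | target

## Step count and risks

Total step count: 11. Longest linear sequence: 10 steps (steps 1 and 3–11; the branch through step 2 is equally long).

Steps most likely to fail:

1. Step 3 (benzannulation). The vinylogous-ester cyclobutenone 4 may open too slowly, so that 4 and the ynol ether 9 oligomerize before vinylketene 10 forms, or the product phenol may be acylated by 10. The fallback generates the same vinylketene at room temperature by photochemical Wolff rearrangement instead of thermal ring opening. Ethyl vinyl ether would be lithiated (t-BuLi, THF, −78 → 0 °C) to 1-ethoxyvinyllithium F1 and acylated with N-methoxy-N-methylacetamide to 3-ethoxybut-3-en-2-one F2. Detrifluoroacetylative diazo transfer (LiN(SiMe3)2, CF3CO2CH2CF3, THF, −78 °C; then MsN3, Et3N, aqueous MeCN) through 5-ethoxy-1,1,1-trifluorohex-5-ene-2,4-dione F3 would give 1-diazo-3-ethoxybut-3-en-2-one F4. Irradiation of F4 with 9 in CH2Cl2 at room temperature, then warming, would pass through 10–13. This fallback sets out from 9 and comes back at 14.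

2. Step 5 (directed metalation and acylation). n-BuLi may instead deprotonate the benzylic and allylic CH2 of the prenyl group or the other ring CH, or the hindered aryllithium may take a proton from the acetamide instead of adding. The fallback avoids aryllithium chemistry: phenol 14 would be formylated at its only free ortho carbon through the magnesium phenoxide (MgCl2, Et3N, paraformaldehyde, MeCN, reflux) to 6-ethoxy-2-hydroxy-4-methoxy-3-(3-methylbut-2-en-1-yl)benzaldehyde F5. Addition of MeMgBr (excess, THF, 0 °C) would give 1-[6-ethoxy-2-hydroxy-4-methoxy-3-(3-methylbut-2-en-1-yl)phenyl]ethan-1-ol F6, and MnO2 (CH2Cl2, rt) would oxidize the benzylic alcohol to the ketone. This fallback sets out from 14 and comes back at 19; steps 4 and 6 are then not needed.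

3. Step 11 (cleavage of the peri ethyl ether). Attack of iodide on an ethyl group is slower than on a methyl group, and long heating may allow exchange or loss of the 4-hydroxyphenoxy group at the electrophilic C2, or damage to the prenyl group. The fallback moves the ether cleavage ahead of the C2–O bond formation, onto a more robust intermediate. Sulfide 22 would be treated with BCl3 (CH2Cl2, −78 → 0 °C) to give 5-hydroxy-7-methoxy-8-(3-methylbut-2-en-1-yl)-2-(methylsulfanyl)-4H-chromen-4-one F7. Oxidation as in step 9, through 5-hydroxy-2-(methanesulfinyl)-7-methoxy-8-(3-methylbut-2-en-1-yl)-4H-chromen-4-one F8, would give 5-hydroxy-2-(methanesulfonyl)-7-methoxy-8-(3-methylbut-2-en-1-yl)-4H-chromen-4-one F9. Displacement with excess hydroquinone 25 (K2CO3, 2 equiv, DMF) would then give the target directly. This fallback sets out from 22 and comes back at 27.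

## Further compounds

F1 | step 3 | 1-ethoxyvinyllithium | [Li]C(OCC)=C
F2 | step 3 | 3-ethoxybut-3-en-2-one | CC(=O)C(OCC)=C
F3 | step 3 | 5-ethoxy-1,1,1-trifluorohex-5-ene-2,4-dione | O=C(CC(=O)C(OCC)=C)C(F)(F)F
F4 | step 3 | 1-diazo-3-ethoxybut-3-en-2-one | [N-]=[N+]=CC(=O)C(OCC)=C
F5 | step 5 | 6-ethoxy-2-hydroxy-4-methoxy-3-(3-methylbut-2-en-1-yl)benzaldehyde | CCOc1cc(OC)c(CC=C(C)C)c(O)c1C=O
F6 | step 5 | 1-[6-ethoxy-2-hydroxy-4-methoxy-3-(3-methylbut-2-en-1-yl)phenyl]ethan-1-ol (racemic) | CCOc1cc(OC)c(CC=C(C)C)c(O)c1C(C)O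
F7 | step 11 | 5-hydroxy-7-methoxy-8-(3-methylbut-2-en-1-yl)-2-(methylsulfanyl)-4H-chromen-4-one | COc1cc(O)c2c(=O)cc(SC)oc2c1CC=C(C)C
F8 | step 11 | 5-hydroxy-2-(methanesulfinyl)-7-methoxy-8-(3-methylbut-2-en-1-yl)-4H-chromen-4-one (racemic at sulfur) | COc1cc(O)c2c(=O)cc(S(C)=O)oc2c1CC=C(C)C
F9 | step 11 | 5-hydroxy-2-(methanesulfonyl)-7-methoxy-8-(3-methylbut-2-en-1-yl)-4H-chromen-4-one | COc1cc(O)c2c(=O)cc(S(C)(=O)=O)oc2c1CC=C(C)C
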